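**Plan**
1. Cuts: first the O–CH3 bond of the C2 branch, whose carbon returns to a formyl group. Then C1–C2 (this opens ring B), then C1–C8a, and last C3–C4.
2. Enabling feature: C1 lies between ring A and the pendant ring C, and each ring has a methoxy group para to C1 (C6-OMe, C4'-OMe). A C1 carbinol therefore ionises to a flat benzhydryl cation. C2 is α to its own branch carbon, which as an aldehyde turns C2 into an enamine carbon.
3. Forward: the C2–C3–C4 chain is built on an acyl oxazolidinone and joined to ring A at C4. Ring C arrives together with C1 by aryllithium addition, and the terminal alkene is cut to the aldehyde. Ring B, the only ring to be made, then closes at C1–C2.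
4. Stereochemistry: C3 comes from the (S)-4-benzyloxazolidinone alkylation. In the closure the 5R imidazolidinone sets C2 as 2R, and the 1,2-trans half-chair passes this on to C1 as 1S (1,3-trans). C2 is then turned to 2S by enolate protonation anti to the pseudo-axial ring C.

Key step: step 7

Numbering: tetralin locants are used. Ring A is the fused dimethoxybenzene ring, ring B the new carbocycle, and ring C the pendant 3,4-dimethoxyphenyl group. The target is (1S,2S,3S), 1,2-cis-2,3-trans.

Assumption: the closure of ring B is taken to place ring C and the enamine carbon trans across the new C1–C2 bond, because both can then be pseudo-equatorial. The catalyst antipode and the later inversion at C2 are chosen on that basis.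

**Step 1**
Reactants: 1 pent-4-enoic acid; 2 (S)-4-benzyloxazolidin-2-one
Product: 4 (4S)-4-benzyl-3-(pent-4-enoyl)-1,3-oxazolidin-2-one, via mixed pivalic anhydride 3 (not isolated)
Conditions: t-BuCOCl, Et3N, THF, −20 °C; then LiCl, 2, −20 °C → rt
Reagents that add atoms: pivaloyl chloride, CC(C)(C)C(=O)Cl (its acyl group sits only in 3 and is absent from 4)
Why: Mixed-anhydride N-acylation of an oxazolidinone, in which the tert-butyl group shields the pivaloyl carbonyl of 3, so the lithium-activated carbamate nitrogen takes the pentenoyl carbonyl and no stereocentre is touched.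

**Step 2**
Reactants: 4 (4S)-4-benzyl-3-(pent-4-enoyl)-1,3-oxazolidin-2-one; 5 2-bromo-4,5-dimethoxybenzyl bromide
Product: 7 (4S)-4-benzyl-3-[(2R)-2-(2-bromo-4,5-dimethoxybenzyl)pent-4-enoyl]-1,3-oxazolidin-2-one, via sodium Z-enolate 6 (not isolated)
Conditions: NaN(SiMe3)2, THF, −78 °C; then 5, −78 → −40 °C
Reagents that add atoms: NaN(SiMe3)2, C[Si](C)(C)[N-][Si](C)(C)C.[Na+] (only the sodium ion of 6; nothing stays in 7)
Why: Evans asymmetric alkylation, in which the chelated Z-enolate 6 meets the reactive benzylic bromide on the face away from the C4 benzyl group of the auxiliary; this forms C3–C4 and sets the future C3 centre (2R in 7), while the aryl bromide and the alkene are inert.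

**Step 3**
Reactants: 7 (4S)-4-benzyl-3-[(2R)-2-(2-bromo-4,5-dimethoxybenzyl)pent-4-enoyl]-1,3-oxazolidin-2-one
Product: 8 (2R)-2-(2-bromo-4,5-dimethoxybenzyl)pent-4-en-1-ol
Conditions: LiBH4, H2O (1 equiv), Et2O, 0 °C; aq. NaOH work-up
Reagents that add atoms: none
Why: Reductive cleavage of the auxiliary, in which hydride attacks the exocyclic imide carbonyl without enolising the α-centre, and the aryl bromide, alkene and aryl ethers are not reduced by LiBH4.

**Step 4**
Reactants: 8 (2R)-2-(2-bromo-4,5-dimethoxybenzyl)pent-4-en-1-ol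
Product: 10 1-bromo-4,5-dimethoxy-2-[(2R)-2-(methoxymethyl)pent-4-en-1-yl]benzene, via sodium alkoxide 9 (not isolated)
Conditions: NaH, THF, 0 °C; then MeI, 0 °C → rt
Reagents that add atoms: iodomethane, CI; NaH, [Na+].[H-] (only the sodium ion of 9)
Why: Williamson ether synthesis on the only acidic site installs the C3 methoxymethyl branch, and the stereocentre carries no acidic hydrogen.

**Step 5**
Reactants: 10 1-bromo-4,5-dimethoxy-2-[(2R)-2-(methoxymethyl)pent-4-en-1-yl]benzene; 11 veratraldehyde (3,4-dimethoxybenzaldehyde)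
Product: 13 (3,4-dimethoxyphenyl){4,5-dimethoxy-2-[(2R)-2-(methoxymethyl)pent-4-en-1-yl]phenyl}methanol (both carbinol epimers), via aryllithium 12 (not isolated)
Conditions: n-BuLi, THF, −78 °C; then 11, −78 → 0 °C; H2O
Reagents that add atoms: n-butyllithium, [Li]CCCC (only the lithium of 12)
Why: Bromine–lithium exchange followed by 1,2-addition to a non-enolisable aldehyde forms C1–C8a; at −78 °C exchange outruns carbolithiation of the remote alkene, and the uncontrolled carbinol centre does not matter because it is erased by ionisation in step 7.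

**Step 6**
Reactants: 13 (3,4-dimethoxyphenyl){4,5-dimethoxy-2-[(2R)-2-(methoxymethyl)pent-4-en-1-yl]phenyl}methanol
Product: 15 (3S)-4-{2-[(3,4-dimethoxyphenyl)(hydroxy)methyl]-4,5-dimethoxyphenyl}-3-(methoxymethyl)butanal (both carbinol epimers), via vicinal diol 14 (not isolated)
Conditions: OsO4 (cat.), NaIO4, 2,6-lutidine, dioxane/H2O, rt
Reagents that add atoms: OsO4, O=[Os](=O)(=O)=O (delivers both new oxygen atoms of 14, one of which stays in 15); NaIO4, [Na+].[O-]I(=O)(=O)=O (restores the osmium oxide as terminal oxidant)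
Why: Lemieux–Johnson oxidation, in which OsO4 dihydroxylates the only alkene and periodate cleaves the 1,2-diol; the benzhydrol has no vicinal oxygen, the veratryl rings are left alone, and 2,6-lutidine keeps the medium non-acidic so that the carbinol does not ionise (the descriptor changes to S through priorities only).

**Step 7**
Reactants: 15 (3S)-4-{2-[(3,4-dimethoxyphenyl)(hydroxy)methyl]-4,5-dimethoxyphenyl}-3-(methoxymethyl)butanal
Product: 17 (1S,2R,3S)-1-(3,4-dimethoxyphenyl)-6,7-dimethoxy-3-(methoxymethyl)-1,2,3,4-tetrahydronaphthalene-2-carbaldehyde (1,2-trans-2,3-cis), via enamine benzhydryl cation 16 (not isolated)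
Conditions: (5R)-5-benzyl-2,2,3-trimethylimidazolidin-4-one·CF3CO2H (20 mol%), In(OTf)3 (10 mol%, added last), CH2Cl2 (0.01 M), 0 °C
Reagents that add atoms: (5R)-5-benzyl-2,2,3-trimethylimidazolidin-4-one, CN1C(=O)[C@@H](Cc2ccccc2)NC1(C)C (bound only in 16 and released on hydrolysis)
Why: Proposed new method: In(OTf)3 ionises either carbinol epimer of 15 to the same planar benzhydryl cation, stabilised by the C6 and C4' methoxy groups, while the imidazolidinone condenses with the aldehyde to an E-enamine; in 16 the enamine carbon C2 bonds to C1, and the water set free hydrolyses the iminium ion and returns both catalysts. The closest known reaction type is the intermolecular organocatalytic SN1 α-alkylation of aldehydes with benzhydrols through imidazolidinone enamines, alone or paired with In(OTf)3; the ring-closing version and a cation without amino donors go beyond it. Ring B closes in a 6-(enolexo) mode on a trigonal cationic carbon, 6-endo-trig when counted on the ring A quinone-methide resonance form and 6-exo-trig on the ring C form. C2 is controlled by the catalyst, whose 5R benzyl group covers one enamine face so that C1 bonds to the face giving 2R. C1 is controlled by the half-chair of the forming ring, in which ring C stays on the C8–H side of the cation, away from the C4 tether, and ends pseudo-equatorial and trans to the pseudo-equatorial enamine carbon, which gives 1S and the 1,3-trans relation with the C3 branch axial. The step needs C-alkylation within the molecule to outrun Friedel–Crafts attack on other veratryl rings, which the six-atom distance between C2 and C1, high dilution and the reversibility of O- and N-capture of this stabilised cation secure, and it needs the catalyst to override the modest bias of C3 for a 2,3-trans closure.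

**Step 8**
Reactants: 17 (1S,2R,3S)-1-(3,4-dimethoxyphenyl)-6,7-dimethoxy-3-(methoxymethyl)-1,2,3,4-tetrahydronaphthalene-2-carbaldehyde
Product: 19 (1S,2S,3S)-1-(3,4-dimethoxyphenyl)-6,7-dimethoxy-3-(methoxymethyl)-1,2,3,4-tetrahydronaphthalene-2-carbaldehyde (1,2-cis-2,3-trans), via potassium enolate 18 (not isolated)
Conditions: KN(SiMe3)2, THF, −78 °C (17 added slowly to the base); then AcOH/THF, −78 °C; cold pH 7 buffer, used without chromatography
Reagents that add atoms: KN(SiMe3)2, C[Si](C)(C)[N-][Si](C)(C)C.[K+] (only the potassium ion of 18)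
Why: Stereoselective kinetic protonation of an enolate, in which allylic strain from the exocyclic C2=CH–O unit and the peri C8–H hold ring C pseudo-axial in 18; the proton therefore reaches C2 axially from the opposite face and the formyl group ends cis to ring C and trans to the C3 branch (2S), the tactic known for turning 1,2-trans aryltetralin lactones into their 1,2-cis epimers.

**Step 9**
Reactants: 19 (1S,2S,3S)-1-(3,4-dimethoxyphenyl)-6,7-dimethoxy-3-(methoxymethyl)-1,2,3,4-tetrahydronaphthalene-2-carbaldehyde
Product: 20 [(1S,2S,3S)-1-(3,4-dimethoxyphenyl)-6,7-dimethoxy-3-(methoxymethyl)-1,2,3,4-tetrahydronaphthalen-2-yl]methanol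
Conditions: NaBH4, MeOH, −20 → 0 °C
Reagents that add atoms: none
Why: Borohydride reduction of the aldehyde is far faster than enolisation at low temperature, so the 2S centre is fixed for good.

**Step 10**
Reactants: 20 [(1S,2S,3S)-1-(3,4-dimethoxyphenyl)-6,7-dimethoxy-3-(methoxymethyl)-1,2,3,4-tetrahydronaphthalen-2-yl]methanol
Product: 22 (1S,2S,3S)-1-(3,4-dimethoxyphenyl)-6,7-dimethoxy-2,3-bis(methoxymethyl)-1,2,3,4-tetrahydronaphthalene (target), via sodium alkoxide 21 (not isolated)
Conditions: NaH, THF, 0 °C; then MeI, rt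
Reagents that add atoms: iodomethane, CI; NaH, [Na+].[H-] (only the sodium ion of 21)
Why: Williamson ether synthesis on the only free hydroxyl group completes the second methoxymethyl branch, and none of the three stereocentres is acidic enough to be disturbed.

**Compound list**
1 | pent-4-enoic acid | C=CCCC(=O)O | starting material
2 | (S)-4-benzyloxazolidin-2-one | O=C1OC[C@H](Cc2ccccc2)N1 | starting material
3 | pent-4-enoic pivalic anhydride | C=CCCC(=O)OC(=O)C(C)(C)C | intermediate
4 | (4S)-4-benzyl-3-(pent-4-enoyl)-1,3-oxazolidin-2-one | C=CCCC(=O)N1[C@@H](Cc2ccccc2)COC1=O | intermediate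
5 | 2-bromo-4,5-dimethoxybenzyl bromide | COc1cc(Br)c(CBr)cc1OC | starting material
6 | sodium (Z)-enolate of 4 | C=CC/C=C(\[O-])N1[C@@H](Cc2ccccc2)COC1=O.[Na+] | intermediate
7 | (4S)-4-benzyl-3-[(2R)-2-(2-bromo-4,5-dimethoxybenzyl)pent-4-enoyl]-1,3-oxazolidin-2-one | C=CC[C@H](Cc1cc(OC)c(OC)cc1Br)C(=O)N1[C@@H](Cc2ccccc2)COC1=O | intermediate
8 | (2R)-2-(2-bromo-4,5-dimethoxybenzyl)pent-4-en-1-ol | OC[C@H](CC=C)Cc1cc(OC)c(OC)cc1Br | intermediate
9 | sodium alkoxide of 8 | [Na+].[O-]C[C@H](CC=C)Cc1cc(OC)c(OC)cc1Br | intermediate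
10 | 1-bromo-4,5-dimethoxy-2-[(2R)-2-(methoxymethyl)pent-4-en-1-yl]benzene | COC[C@H](CC=C)Cc1cc(OC)c(OC)cc1Br | intermediate
11 | veratraldehyde | COc1ccc(C=O)cc1OC | starting material
12 | {4,5-dimethoxy-2-[(2R)-2-(methoxymethyl)pent-4-en-1-yl]phenyl}lithium | COC[C@H](CC=C)Cc1cc(OC)c(OC)cc1[Li] | intermediate
13 | (3,4-dimethoxyphenyl){4,5-dimethoxy-2-[(2R)-2-(methoxymethyl)pent-4-en-1-yl]phenyl}methanol, both carbinol epimers | COC[C@H](CC=C)Cc1cc(OC)c(OC)cc1C(O)c1ccc(OC)c(OC)c1 | intermediate
14 | (4S)-5-{2-[(3,4-dimethoxyphenyl)(hydroxy)methyl]-4,5-dimethoxyphenyl}-4-(methoxymethyl)pentane-1,2-diol, carbinol centres mixed | COC[C@H](CC(O)CO)Cc1cc(OC)c(OC)cc1C(O)c1ccc(OC)c(OC)c1 | intermediate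
15 | (3S)-4-{2-[(3,4-dimethoxyphenyl)(hydroxy)methyl]-4,5-dimethoxyphenyl}-3-(methoxymethyl)butanal, both carbinol epimers | COC[C@H](CC=O)Cc1cc(OC)c(OC)cc1C(O)c1ccc(OC)c(OC)c1 | intermediate
16 | E-enamine of 15 and the 5R imidazolidinone, ionised at C1 to the benzhydryl cation | COC[C@H](/C=C/N1[C@H](Cc2ccccc2)C(=O)N(C)C1(C)C)Cc1cc(OC)c(OC)cc1[CH+]c1ccc(OC)c(OC)c1 | intermediate
17 | (1S,2R,3S)-1-(3,4-dimethoxyphenyl)-6,7-dimethoxy-3-(methoxymethyl)-1,2,3,4-tetrahydronaphthalene-2-carbaldehyde | COC[C@H]1Cc2cc(OC)c(OC)cc2[C@H](c2ccc(OC)c(OC)c2)[C@H]1C=O | intermediate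
18 | potassium enolate of 17 (exocyclic C2=CH–OK, C1 and C3 unchanged) | COC[C@H]1Cc2cc(OC)c(OC)cc2[C@H](c2ccc(OC)c(OC)c2)C1=C[O-].[K+] | intermediate
19 | (1S,2S,3S)-1-(3,4-dimethoxyphenyl)-6,7-dimethoxy-3-(methoxymethyl)-1,2,3,4-tetrahydronaphthalene-2-carbaldehyde | COC[C@H]1Cc2cc(OC)c(OC)cc2[C@H](c2ccc(OC)c(OC)c2)[C@@H]1C=O | intermediate
20 | [(1S,2S,3S)-1-(3,4-dimethoxyphenyl)-6,7-dimethoxy-3-(methoxymethyl)-1,2,3,4-tetrahydronaphthalen-2-yl]methanol | COC[C@H]1Cc2cc(OC)c(OC)cc2[C@H](c2ccc(OC)c(OC)c2)[C@@H]1CO | intermediate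
21 | sodium alkoxide of 20 | COC[C@H]1Cc2cc(OC)c(OC)cc2[C@H](c2ccc(OC)c(OC)c2)[C@@H]1C[O-].[Na+] | intermediate
22 | (1S,2S,3S)-1-(3,4-dimethoxyphenyl)-6,7-dimethoxy-2,3-bis(methoxymethyl)-1,2,3,4-tetrahydronaphthalene | COC[C@H]1Cc2cc(OC)c(OC)cc2[C@H](c2ccc(OC)c(OC)c2)[C@@H]1COC | target

**Totals**
Total step count: 10. Longest linear sequence: 10 steps (1 → 22).

**Steps most likely to fail**

Step 7.
- The main danger is poor facial selectivity at the cationic carbon C1.
- The catalyst may also fail to override the C3 bias.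
- The ring may close through the enol without the amine, in which case C3 alone would decide the outcome.
- Intermolecular Friedel–Crafts arylation or lasting N-alkylation of the catalyst could drain the cation.

The fallback uses known reactions only. It still closes ring B at C1–C2, but as an aldol condensation, and brings ring C in afterwards. It sets out from 10 and comes back at 19.
- Bromine–lithium exchange to 12 and a DMF quench should give the aryl aldehyde F1.
- OsO4/NaIO4 cleaves its alkene through the diol F2 to the dialdehyde F3.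
- Pyrrolidine/AcOH then effects the intramolecular aldol condensation, in which only the aliphatic aldehyde can enolise, to the dihydronaphthalene enal F4.
- Copper-mediated conjugate addition of commercial 3,4-dimethoxyphenylmagnesium bromide (CuBr·SMe2, Me3SiCl, THF, −78 °C) should place ring C on C1 from the face away from the C3 branch. This secures the 1,3-trans relation and gives the trimethylsilyl enol ether F5.
- Cold dilute acid then protonates C2 anti to the new pseudo-axial aryl group and leads to 19.

Step 8.
- The aldehyde enolate may self-condense.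
- Deprotonation at the hindered C2–H may be incomplete.
- O-protonation may be followed by unselective tautomerisation.
- The new centre may re-epimerise during work-up.

The fallback replaces proton delivery by hydrogen delivery from a metal surface. It sets out from 17 and comes back at 20.
- t-BuMe2SiOTf/Et3N converts 17 into the tert-butyldimethylsilyl enol ether F6.
- Hydrogenation (H2, Pd/C, EtOAc) should add hydrogen to C2 on the face away from the pseudo-axial ring C and give the silyl ether F7.
- Bu4NF then frees 20.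

Step 6.
- Material may be lost by premature ionisation of the benzhydrol during oxidative cleavage or chromatography.
- The aldehyde may be over-oxidised.

The fallback changes the order of events so that the sensitive carbinol never meets the oxidant. It sets out from 10 and comes back at 15.
- OsO4/NaIO4 cleaves 10 through the bromo diol F8 to the bromo aldehyde F9.
- HC(OMe)3/MeOH with pyridinium tosylate masks F9 as the dimethyl acetal F10.
- Bromine–lithium exchange gives the aryllithium F11, which adds to 11 to form the benzhydrol acetal F12.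
- LiBF4 in wet MeCN then unmasks the aldehyde. Any transient ionisation of the carbinol in this wet medium is simply reversed by water.

**Further compounds**
F1 | step 7 | 4,5-dimethoxy-2-[(2R)-2-(methoxymethyl)pent-4-en-1-yl]benzaldehyde | COC[C@H](CC=C)Cc1cc(OC)c(OC)cc1C=O
F2 | step 7 | 2-[(2S)-4,5-dihydroxy-2-(methoxymethyl)pentyl]-4,5-dimethoxybenzaldehyde (carbinol epimers) | COC[C@H](CC(O)CO)Cc1cc(OC)c(OC)cc1C=O
F3 | step 7 | 4,5-dimethoxy-2-[(2S)-2-(methoxymethyl)-4-oxobutyl]benzaldehyde | COC[C@H](CC=O)Cc1cc(OC)c(OC)cc1C=O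
F4 | step 7 | (3S)-6,7-dimethoxy-3-(methoxymethyl)-3,4-dihydronaphthalene-2-carbaldehyde | COC[C@H]1Cc2cc(OC)c(OC)cc2C=C1C=O
F5 | step 7 | trimethylsilyl enol ether of 19 (exocyclic C2=CH–OSiMe3, ring C and C3 branch trans) | COC[C@H]1Cc2cc(OC)c(OC)cc2[C@H](c2ccc(OC)c(OC)c2)C1=CO[Si](C)(C)C
F6 | step 8 | tert-butyldimethylsilyl enol ether of 17 (exocyclic C2=CH–OSi, ring C and C3 branch trans) | COC[C@H]1Cc2cc(OC)c(OC)cc2[C@H](c2ccc(OC)c(OC)c2)C1=CO[Si](C)(C)C(C)(C)C
F7 | step 8 | tert-butyldimethylsilyl ether of 20 | COC[C@H]1Cc2cc(OC)c(OC)cc2[C@H](c2ccc(OC)c(OC)c2)[C@@H]1CO[Si](C)(C)C(C)(C)C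
F8 | step 6 | (4S)-5-(2-bromo-4,5-dimethoxyphenyl)-4-(methoxymethyl)pentane-1,2-diol (carbinol epimers) | COC[C@H](CC(O)CO)Cc1cc(OC)c(OC)cc1Br
F9 | step 6 | (3S)-4-(2-bromo-4,5-dimethoxyphenyl)-3-(methoxymethyl)butanal | COC[C@H](CC=O)Cc1cc(OC)c(OC)cc1Br
F10 | step 6 | 1-bromo-2-[(2S)-4,4-dimethoxy-2-(methoxymethyl)butyl]-4,5-dimethoxybenzene | COC[C@H](CC(OC)OC)Cc1cc(OC)c(OC)cc1Br
F11 | step 6 | {2-[(2S)-4,4-dimethoxy-2-(methoxymethyl)butyl]-4,5-dimethoxyphenyl}lithium | COC[C@H](CC(OC)OC)Cc1cc(OC)c(OC)cc1[Li]
F12 | step 6 | {2-[(2S)-4,4-dimethoxy-2-(methoxymethyl)butyl]-4,5-dimethoxyphenyl}(3,4-dimethoxyphenyl)methanol (carbinol epimers) | COC[C@H](CC(OC)OC)Cc1cc(OC)c(OC)cc1C(O)c1ccc(OC)c(OC)c1
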